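The core is numbered as a 7-oxabicyclo[4.1.0]heptan-2-one: C1 (methyl, oxirane), C2 (ketone), C3 (tiglate), C4 (side chain), C6 (oxirane CH), O7. The route rests on the C1–C2 bond. The C2 ketone beside the tertiary C1–O7 bond is an acyloin retron, and O7–C6 can arise by displacing a leaving group. The precursor, an open-chain 6-oxoheptanal with a mesylate at its own C5, is cut out of (S)-carvone by cleaving its ring alkene. A carbene-catalysed aldehyde–ketone benzoin closure whose alkoxide expels the mesylate then builds cyclohexanone, oxirane, quaternary C1 and the oxirane face cis to the side chain in one operation. Oxygenation at C3 and chain extension follow.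

Key step: step 5

Assumption: bicycle locants are used for all cyclic compounds, and the carbinol centre formed in step 9 is left unassigned because step 10 removes it.

Step 1
Reactants: 1 (S)-(+)-carvone
Product: 2 (1S,4S,6S)-1-methyl-4-(prop-1-en-2-yl)-7-oxabicyclo[4.1.0]heptan-2-one (oxirane trans to the isopropenyl group)
Conditions: 30% aq H2O2, NaOH (cat.), MeOH, 0 °C
Reagents that add atoms: hydrogen peroxide, OO
Why: Weitz–Scheffer nucleophilic epoxidation reacts only at the electron-poor enone alkene, and axial attack of hydroperoxide anti to the equatorial isopropenyl group should place the oxirane trans to it.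

Step 2
Reactants: 2 epoxy ketone
Product: 3 (1R,2R,4R,6S)-1-methyl-4-(prop-1-en-2-yl)-7-oxabicyclo[4.1.0]heptan-2-ol (hydroxyl cis to the oxirane oxygen and trans to the isopropenyl group)
Conditions: LiBH(s-Bu)3, THF, −78 °C; H2O
Reagents that add atoms: none
Why: Diastereoselective ketone reduction with a bulky trialkylborohydride, in which hydride should arrive equatorially on the face remote from the oxirane oxygen and so set the axial C2 carbinol cis to the oxirane and trans to the isopropenyl group.

Step 3
Reactants: 3 epoxy alcohol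
Product: 4 (1S,2R,4S,6S)-1-methyl-4-(prop-1-en-2-yl)-7-oxabicyclo[4.1.0]heptan-2-yl methanesulfonate
Conditions: MsCl, Et3N, CH2Cl2, 0 °C
Reagents that add atoms: methanesulfonyl chloride, CS(=O)(=O)Cl
Why: Sulfonylation of a secondary alcohol with retention at carbon; the mesylate shields this oxygen from the glycol cleavage of step 4 and is the nucleofuge of step 5.

Step 4
Reactants: 4 epoxy mesylate
Product: 6 (3R,5R)-5-(methylsulfonyloxy)-6-oxo-3-(prop-1-en-2-yl)heptanal, via trans-diol mesylate 5 (not isolated)
Conditions: H5IO6, THF/H2O, 0 °C to rt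
Reagents that add atoms: water, O
Why: Periodic acid opens the trisubstituted oxirane to the trans-diol and cleaves it in the same flask (Malaprade glycol cleavage), leaving the 1,1-disubstituted alkene, the mesylate and both existing stereocentres untouched.

Step 5
Reactants: 6 keto aldehyde mesylate
Product: 9 (1S,4R,6S)-1-methyl-4-(prop-1-en-2-yl)-7-oxabicyclo[4.1.0]heptan-2-one (oxirane cis to the isopropenyl group), via Breslow intermediate 7 (not isolated), via ketol mesylate 8 (not isolated)
Conditions: 2-(pentafluorophenyl)-6,7-dihydro-5H-pyrrolo[2,1-c][1,2,4]triazol-2-ium tetrafluoroborate (15 mol %), Cs2CO3 (1.5 equiv), THF (0.02 M), 0 °C to rt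
Reagents that add atoms: none
Why: Proposed new method: the carbene adds to the aldehyde of 6, proton transfer gives the acyl anion equivalent 7, its nucleophilic carbon attacks the methyl ketone (new C1–C2 bond), and the tertiary alkoxide of 8 displaces the antiperiplanar mesylate before or after release of the carbene. The closest known reaction type is the carbene-catalysed intramolecular crossed aldehyde–ketone benzoin reaction, established for six-membered α-ketols, joined here to the oxirane closure that ends a Darzens condensation; an α-sulfonyloxy ketone has not been used as the acceptor. The cyclohexanone closes 6-exo-trig and the oxirane 3-exo-tet. C1 is controlled by a chair transition state with the isopropenyl and C1-methyl groups equatorial and the C–OMs bond axial and anti to the carbonyl dipole (Cornforth arrangement), so the new C–O bond is axial and trans to the mesylate, while C6 is set by stereospecific inversion of the carbinol centre made in step 2. Benzoin addition to a ketone can revert under carbene catalysis whereas oxirane closure cannot, so only the trans-diaxial ketol should be drained to 9. The step needs carbonyl addition to outrun direct displacement of the mesylate, aldol closure and epimerisation next to the ketone, which intramolecularity, high dilution, the hindered secondary sulfonate and a mild carbonate base should secure.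

Step 6
Reactants: 9 cis-epoxy ketone
Product: 11 (1S,3S,4S,6S)-3-hydroxy-1-methyl-4-(prop-1-en-2-yl)-7-oxabicyclo[4.1.0]heptan-2-one (hydroxyl trans to the isopropenyl group and to the oxirane oxygen), via potassium enolate 10 (not isolated)
Conditions: KN(SiMe3)2, THF, −78 °C; 2-(phenylsulfonyl)-3-phenyloxaziridine, −78 °C; AcOH
Reagents that add atoms: 2-(phenylsulfonyl)-3-phenyloxaziridine, O=S(=O)(c1ccccc1)N1OC1c1ccccc1
Why: Enolate hydroxylation with an N-sulfonyloxaziridine, in which C3 is the only enolisable position and the oxidant should approach anti to the neighbouring isopropenyl group to give the trans, diequatorial ketol, also the thermodynamically preferred epimer.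

Step 7
Reactants: 11 hydroxy ketone; 12 tigloyl chloride
Product: 13 (1S,3S,4S,6S)-1-methyl-2-oxo-4-(prop-1-en-2-yl)-7-oxabicyclo[4.1.0]heptan-3-yl (E)-2-methylbut-2-enoate
Conditions: pyridine, DMAP (cat.), CH2Cl2, 0 °C to rt
Reagents that add atoms: none
Why: DMAP-catalysed acylation of the secondary alcohol with retention at C3; the (E)-geometry of the tigloyl unit is the stable one and is not at risk.

Step 8
Reactants: 13 tiglate
Product: 15 (1S,3S,4S,6S)-1-methyl-2-oxo-4-(3-oxoprop-1-en-2-yl)-7-oxabicyclo[4.1.0]heptan-3-yl (E)-2-methylbut-2-enoate, via allylic alcohol 14 (not isolated)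
Conditions: SeO2 (0.3 equiv), t-BuOOH, CH2Cl2, rt; crude: DMP, CH2Cl2, rt
Reagents that add atoms: selenium dioxide, O=[Se]=O; tert-butyl hydroperoxide, CC(C)(C)OO
Why: Riley-type allylic oxidation (ene reaction, then [2,3]-sigmatropic shift) should pick the electron-rich 1,1-disubstituted alkene over the conjugated tiglate, and the periodinane converges alcohol and aldehyde on the enal without touching a stereocentre.

Step 9
Reactants: 15 enal; 16 trimethyl[(2-methylbut-3-yn-2-yl)oxy]silane
Product: 20 (1S,3S,4S,6S)-4-[(4E)-3,6-dihydroxy-6-methylhepta-1,4-dien-2-yl]-1-methyl-2-oxo-7-oxabicyclo[4.1.0]heptan-3-yl (E)-2-methylbut-2-enoate (both carbinol epimers), via alkenylzirconocene chloride 17 (not isolated), via alkenyl(methyl)zinc 18 (not isolated), via silyl ether adduct 19 (not isolated)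
Conditions: 16, Cp2Zr(H)Cl, CH2Cl2, rt; Me2Zn, −65 °C; 15, 0 °C; aq NH4Cl; crude: Bu4NF, AcOH, THF, 0 °C
Reagents that add atoms: none
Why: Hydrozirconation of the terminal alkyne (syn addition, metal at the terminus) fixes the (E)-alkene, the alkenylzinc from zirconium-to-zinc transmetalation adds 1,2 to the aldehyde while ketone, ester and oxirane are left alone, and buffered fluoride removes the labile silyl ether.

Step 10
Reactants: 20 diol
Product: 21 target CNP0263368.1
Conditions: DMP, CH2Cl2, 0 °C to rt
Reagents that add atoms: none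
Why: Periodinane oxidation of the secondary bis-allylic alcohol under near-neutral conditions should give the cross-conjugated dienone, and the tertiary alcohol cannot be oxidised.

Compound list
1 | (S)-(+)-carvone, (5S)-2-methyl-5-(prop-1-en-2-yl)cyclohex-2-en-1-one | C=C(C)[C@@H]1CC(=O)C(C)=CC1 | starting material
2 | (1S,4S,6S)-1-methyl-4-(prop-1-en-2-yl)-7-oxabicyclo[4.1.0]heptan-2-one | C=C(C)[C@@H]1CC(=O)[C@@]2(C)O[C@H]2C1 | intermediate
3 | (1R,2R,4R,6S)-1-methyl-4-(prop-1-en-2-yl)-7-oxabicyclo[4.1.0]heptan-2-ol | C=C(C)[C@@H]1C[C@@H](O)[C@@]2(C)O[C@H]2C1 | intermediate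
4 | (1S,2R,4S,6S)-1-methyl-4-(prop-1-en-2-yl)-7-oxabicyclo[4.1.0]heptan-2-yl methanesulfonate | C=C(C)[C@@H]1C[C@@H](OS(C)(=O)=O)[C@@]2(C)O[C@H]2C1 | intermediate
5 | (1R,2R,3S,5S)-2,3-dihydroxy-2-methyl-5-(prop-1-en-2-yl)cyclohexyl methanesulfonate (not isolated) | C=C(C)[C@@H]1C[C@@H](OS(C)(=O)=O)[C@](C)(O)[C@@H](O)C1 | intermediate
6 | (3R,5R)-5-(methylsulfonyloxy)-6-oxo-3-(prop-1-en-2-yl)heptanal | C=C(C)[C@@H](CC=O)C[C@@H](OS(C)(=O)=O)C(C)=O | intermediate
7 | Breslow intermediate, enaminol from 6 and the triazolylidene (not isolated) | C=C(C)[C@@H](CC(O)=C1N(c2c(F)c(F)c(F)c(F)c2F)N=C2CCCN12)C[C@@H](OS(C)(=O)=O)C(C)=O | intermediate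
8 | (1R,2S,5R)-2-hydroxy-2-methyl-3-oxo-5-(prop-1-en-2-yl)cyclohexyl methanesulfonate (not isolated) | C=C(C)[C@@H]1C[C@@H](OS(C)(=O)=O)[C@](C)(O)C(=O)C1 | intermediate
9 | (1S,4R,6S)-1-methyl-4-(prop-1-en-2-yl)-7-oxabicyclo[4.1.0]heptan-2-one | C=C(C)[C@@H]1C[C@@H]2O[C@]2(C)C(=O)C1 | intermediate
10 | potassium C2–C3 enolate of 9 (not isolated) | C=C(C)[C@@H]1C[C@@H]2O[C@]2(C)C([O-])=C1.[K+] | intermediate
11 | (1S,3S,4S,6S)-3-hydroxy-1-methyl-4-(prop-1-en-2-yl)-7-oxabicyclo[4.1.0]heptan-2-one | C=C(C)[C@@H]1C[C@@H]2O[C@]2(C)C(=O)[C@H]1O | intermediate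
12 | tigloyl chloride, (E)-2-methylbut-2-enoyl chloride | O=C(Cl)/C(C)=C/C | starting material
13 | (1S,3S,4S,6S)-1-methyl-2-oxo-4-(prop-1-en-2-yl)-7-oxabicyclo[4.1.0]heptan-3-yl (E)-2-methylbut-2-enoate | C=C(C)[C@@H]1C[C@@H]2O[C@]2(C)C(=O)[C@H]1OC(=O)/C(C)=C/C | intermediate
14 | 4-(3-hydroxyprop-1-en-2-yl) analogue of 13 (not isolated) | C=C(CO)[C@@H]1C[C@@H]2O[C@]2(C)C(=O)[C@H]1OC(=O)/C(C)=C/C | intermediate
15 | 4-(3-oxoprop-1-en-2-yl) analogue of 13 (enal) | C=C(C=O)[C@@H]1C[C@@H]2O[C@]2(C)C(=O)[C@H]1OC(=O)/C(C)=C/C | intermediate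
16 | trimethyl[(2-methylbut-3-yn-2-yl)oxy]silane | C#CC(C)(C)O[Si](C)(C)C | starting material
17 | chloro[(E)-3-methyl-3-(trimethylsilyloxy)but-1-enyl]zirconocene (not isolated) | C[Si](C)(C)OC(C)(C)/C=C/[Zr](Cl)(C1C=CC=C1)C1C=CC=C1 | intermediate
18 | methyl[(E)-3-methyl-3-(trimethylsilyloxy)but-1-enyl]zinc (not isolated) | C[Zn]/C=C/C(C)(C)O[Si](C)(C)C | intermediate
19 | tertiary trimethylsilyl ether of 20 (not isolated) | C=C(C(O)/C=C/C(C)(C)O[Si](C)(C)C)[C@@H]1C[C@@H]2O[C@]2(C)C(=O)[C@H]1OC(=O)/C(C)=C/C | intermediate
20 | (1S,3S,4S,6S)-4-[(4E)-3,6-dihydroxy-6-methylhepta-1,4-dien-2-yl]-1-methyl-2-oxo-7-oxabicyclo[4.1.0]heptan-3-yl (E)-2-methylbut-2-enoate | C=C(C(O)/C=C/C(C)(C)O)[C@@H]1C[C@@H]2O[C@]2(C)C(=O)[C@H]1OC(=O)/C(C)=C/C | intermediate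
21 | (1S,3S,4S,6S)-4-[(4E)-6-hydroxy-6-methyl-3-oxohepta-1,4-dien-2-yl]-1-methyl-2-oxo-7-oxabicyclo[4.1.0]heptan-3-yl (E)-2-methylbut-2-enoate | C=C(C(=O)/C=C/C(C)(C)O)[C@@H]1C[C@@H]2O[C@]2(C)C(=O)[C@H]1OC(=O)/C(C)=C/C | target

Total step count: 10. Longest linear sequence: 10 steps (1 to 21).

Steps most likely to fail

Step 5 (proposed new method).
- What may go wrong: direct displacement of the mesylate by the acyl anion equivalent with closure of a five-membered ring. Other failure modes are alkylation of the carbene, base-induced epimerisation or elimination next to the ketone, and intramolecular aldol closure.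
- Fallback, from 3 back to 9, separates the C–C bond formation from the oxirane closure and uses only known chemistry. The hydroxyl of 3 is silylated (TBSOTf, 2,6-lutidine) to the tert-butyldimethylsilyl ether F1, and H5IO6 cleavage as in step 4 gives the α-silyloxy keto aldehyde F2.
- The established carbene-catalysed crossed benzoin cyclisation (the same triazolium salt or a chiral aminoindanol-derived analogue, Et3N, THF) then gives the protected ketol F3 with no leaving group present. Bu4NF frees the keto diol F4, MsCl/Et3N sulfonylates only the secondary hydroxyl to give 8, and DBU closes the oxirane to 9.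

Step 6.
- What may go wrong: opening of the oxirane or Favorskii-type ring contraction triggered by the free enolate, capture of the enolate by the spent oxidant, and poor facial selectivity.
- Fallback, from 9 back to 11, is a Rubottom oxidation. Deprotonation with LiN(SiMe3)2 in the presence of Me3SiCl (internal quench, −78 °C) traps the enolate at once as the trimethylsilyl enol ether F5.
- One equivalent of dimethyldioxirane in acetone at −78 °C oxidises this most electron-rich alkene, with silyl migration, to the α-silyloxy ketone F6. Dilute citric acid in MeOH then gives 11.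

Step 8.
- What may go wrong: poor site selectivity (attack at the tertiary allylic C4–H or at the tiglate methyl groups) and over-oxidation.
- Fallback, from 13 back to 15, starts with ene-type allylic chlorination by hypochlorous acid generated from Ca(OCl)2 and CO2 in CH2Cl2/H2O, which gives the allylic chloride F7.
- Oxidation of this activated halide with N-methylmorpholine N-oxide in MeCN (Kornblum-type oxidation) returns the enal 15.

Further compounds
F1 | step 5 | tert-butyldimethylsilyl ether of 3 | C=C(C)[C@@H]1C[C@@H](O[Si](C)(C)C(C)(C)C)[C@@]2(C)O[C@H]2C1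
F2 | step 5 | (3R,5R)-5-(tert-butyldimethylsilyloxy)-6-oxo-3-(prop-1-en-2-yl)heptanal | C=C(C)[C@@H](CC=O)C[C@@H](O[Si](C)(C)C(C)(C)C)C(C)=O
F3 | step 5 | 3-O-tert-butyldimethylsilyl ether of F4 | C=C(C)[C@@H]1C[C@@H](O[Si](C)(C)C(C)(C)C)[C@](C)(O)C(=O)C1
F4 | step 5 | (2S,3R,5R)-2,3-dihydroxy-2-methyl-5-(prop-1-en-2-yl)cyclohexan-1-one | C=C(C)[C@@H]1C[C@@H](O)[C@](C)(O)C(=O)C1
F5 | step 6 | trimethylsilyl enol ether of 9 | C=C(C)[C@@H]1C[C@@H]2O[C@]2(C)C(O[Si](C)(C)C)=C1
F6 | step 6 | trimethylsilyl ether of 11 | C=C(C)[C@@H]1C[C@@H]2O[C@]2(C)C(=O)[C@H]1O[Si](C)(C)C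
F7 | step 8 | 4-(3-chloroprop-1-en-2-yl) analogue of 13 | C=C(CCl)[C@@H]1C[C@@H]2O[C@]2(C)C(=O)[C@H]1OC(=O)/C(C)=C/C
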